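**Strategy.** The route builds the phloroglucinol ring A last. Its alternating oxygens at C5, C7 and C8a (ring oxygen O1) match a 1-methoxy-1,3-bis(trimethylsilyloxy)buta-1,3-diene (C5–C8) joined to the C4a=C8a alkene of a ring C enone. The key step is a Diels–Alder benzannulation in which a (2S)-2-aryl-5-(phenylsulfinyl)-2,3-dihydropyran-4-one, carrying the complete ring B and the C2 stereocentre, forms C4a–C5 and C8–C8a, then loses benzenesulfenic acid and methoxytrimethylsilane to give the 5,7-dihydroxychromanone in one operation. The precursor comes from a catalytic asymmetric acetate aldol on the fully decorated ring B aldehyde, sulfoxide acylation and aminomethylene ring closure.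

Key step: step 11

Remark: racemic methyl phenyl sulfoxide is used, so 13, 15, 16 and 20 are mixtures at sulfur (20 also at C4a, C5 and C8a); all of these centres disappear in step 11.

Abbreviation: Ar = 4-methoxy-3-[(E)-3-methylbuta-1,3-dienyl]-5-(3-methylbut-2-enyl)phenyl.

**Step 1**
Reactants: 1 3-bromo-4-hydroxybenzaldehyde
Product: 2 3-bromo-4-hydroxy-5-iodobenzaldehyde
Conditions: NIS, AcOH, 25 °C
Reagents that add atoms: N-iodosuccinimide, O=C1CCC(=O)N1I
Why: Electrophilic aromatic iodination is steered by the phenol to its only free ortho position, which is also meta to the deactivating formyl group.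

**Step 2**
Reactants: 2 3-bromo-4-hydroxy-5-iodobenzaldehyde
Product: 3 3-bromo-5-iodo-4-methoxybenzaldehyde
Conditions: MeI, K2CO3, DMF, 25 °C
Reagents that add atoms: iodomethane, CI
Why: Williamson O-methylation of the acidic, doubly ortho-halogenated phenoxide is fast and leaves the aldehyde and both halides untouched.

**Step 3**
Reactants: 3 3-bromo-5-iodo-4-methoxybenzaldehyde; 4 2-methylbut-3-en-2-ol
Product: 5 3-bromo-5-[(E)-3-hydroxy-3-methylbut-1-enyl]-4-methoxybenzaldehyde
Conditions: Pd(OAc)2 (3 mol %), Bu4NCl, NaHCO3, DMF, 50 °C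
Reagents that add atoms: none
Why: In this ligand-free phase-transfer Heck reaction, zerovalent palladium inserts into C–I far faster than into C–Br, and syn insertion followed by beta-hydride elimination from the benzylic carbon gives only the E styrenyl tertiary alcohol.

**Step 4**
Reactants: 5 3-bromo-5-[(E)-3-hydroxy-3-methylbut-1-enyl]-4-methoxybenzaldehyde; 6 4,4,5,5-tetramethyl-2-(3-methylbut-2-enyl)-1,3,2-dioxaborolane
Product: 7 3-[(E)-3-hydroxy-3-methylbut-1-enyl]-4-methoxy-5-(3-methylbut-2-enyl)benzaldehyde
Conditions: Pd2(dba)3 (2 mol %), t-BuXPhos (8 mol %), aq K3PO4, THF, 40 °C, 6 added slowly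
Reagents that add atoms: none
Why: In this Suzuki–Miyaura coupling at the remaining bromide, the bulky di-tert-butyl biaryl phosphine lets the allylpalladium intermediate settle on its unhindered terminus before reductive elimination, giving the linear prenyl arene, while the low temperature and slow addition of the boronate hold back uncatalysed allylboration of the aldehyde.

**Step 5**
Reactants: 7 3-[(E)-3-hydroxy-3-methylbut-1-enyl]-4-methoxy-5-(3-methylbut-2-enyl)benzaldehyde
Product: 8 4-methoxy-3-[(E)-3-methylbuta-1,3-dienyl]-5-(3-methylbut-2-enyl)benzaldehyde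
Conditions: methyl N-(triethylammoniosulfonyl)carbamate (inner salt), THF, 50 °C
Reagents that add atoms: none
Why: Dehydration through the sulfamate ester of the tertiary allylic alcohol (syn elimination) can only remove a methyl hydrogen, so the isopropenyl terminus forms under neutral conditions and the E styrenyl alkene is not disturbed.

**Step 6**
Reactants: 8 4-methoxy-3-[(E)-3-methylbuta-1,3-dienyl]-5-(3-methylbut-2-enyl)benzaldehyde; 9 1-(tert-butyldimethylsilyloxy)-1-methoxyethene
Product: 11 methyl (3S)-3-hydroxy-3-Ar-propanoate, via silyl ether 10 (not isolated)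
Conditions: Ti(OiPr)4 (5 mol %), Schiff base of 2-amino-2'-hydroxy-1,1'-binaphthyl and 3-bromo-5-tert-butylsalicylaldehyde (antipode that directs Si-face attack), 3,5-di-tert-butylsalicylic acid, Et2O, 0 °C; then Bu4NF, AcOH, THF, 0 → 25 °C
Reagents that add atoms: none
Why: In this catalytic enantioselective Mukaiyama acetate aldol reaction the chiral tetravalent titanium complex binds the aldehyde and blocks its Re face, so the ketene acetal adds to the Si face and sets the (S)-carbinol, and acetic-acid-buffered fluoride then removes silicon without retro-aldol cleavage or elimination.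

**Step 7**
Reactants: 11 methyl (3S)-3-hydroxy-3-Ar-propanoate; 12 methyl phenyl sulfoxide (racemic)
Product: 13 (4S)-4-hydroxy-4-Ar-1-(phenylsulfinyl)butan-2-one
Conditions: 12 (4 equiv), LDA (4 equiv), THF, −78 °C; then 11, −78 → −40 °C; aq NH4Cl
Reagents that add atoms: none
Why: Claisen-type acylation of the alpha-sulfinyl carbanion by the methyl ester should proceed as it does for other unprotected beta-hydroxy esters, with excess carbanion absorbing the hydroxyl and product protons, and the carbinol centre takes no part.

**Step 8**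
Reactants: 13 (4S)-4-hydroxy-4-Ar-1-(phenylsulfinyl)butan-2-one; 14 N,N-dimethylformamide dimethyl acetal
Product: 16 (2S)-2-Ar-5-(phenylsulfinyl)-2,3-dihydro-4H-pyran-4-one, via enaminone 15 (not isolated)
Conditions: 14 (1.5 equiv), CH2Cl2, 25 °C; then BF3·OEt2 (1.2 equiv), −20 → 0 °C; aq NaHCO3
Reagents that add atoms: none
Why: Knoevenagel-type aminomethylenation of the active methylene between ketone and sulfoxide gives the enaminone, and Lewis-acid-promoted 6-endo addition–elimination of the carbinol oxygen at the aminomethylene carbon expels dimethylamine and closes ring C without touching the C2–O or C2–H bond.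

**Step 9**
Reactants: 17 methyl acetoacetate
Product: 18 methyl 3-(trimethylsilyloxy)but-2-enoate
Conditions: Me3SiCl, Et3N, hexane, 25 °C
Reagents that add atoms: chlorotrimethylsilane, C[Si](C)(C)Cl
Why: Soft enolisation of the beta-keto ester with an amine base and O-silylation gives the silyl enol ether (silyl enol ether formation).

**Step 10**
Reactants: 18 methyl 3-(trimethylsilyloxy)but-2-enoate
Product: 19 1-methoxy-1,3-bis(trimethylsilyloxy)buta-1,3-diene
Conditions: LDA, THF, −78 °C; then Me3SiCl, −78 → 0 °C
Reagents that add atoms: chlorotrimethylsilane, C[Si](C)(C)Cl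
Why: Gamma-deprotonation of the vinylogous ester by the lithium amide gives a dienolate that is silylated on oxygen to the ketene silyl acetal (dienolate O-silylation), whose acetal geometry is irrelevant.

**Step 11**
Reactants: 16 (2S)-2-Ar-5-(phenylsulfinyl)-2,3-dihydro-4H-pyran-4-one; 19 1-methoxy-1,3-bis(trimethylsilyloxy)buta-1,3-diene
Product: 23 (2S)-5,7-dihydroxy-2-Ar-chroman-4-one (target), via cycloadduct 20 (not isolated), via ketal diene 21 (not isolated), via 7-O-silyl flavanone 22 (not isolated)
Conditions: 19 (4 equiv), toluene, 60 → 95 °C; then aq citric acid, THF, 0 °C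
Reagents that add atoms: none
Why: Proposed new method: the geminal acyl and sulfinyl groups on C4a outweigh the donor effect of O1, so C8a of 16 accepts the nucleophilic CH2 terminus of diene 19 while the ketene acetal carbon bonds to C4a, either in an asynchronous concerted (4+2) cycloaddition or by Mukaiyama–Michael addition followed by 6-exo-trig closure of the sulfinyl-stabilised enolate on the ester-level carbon, both paths closing the six-membered carbocyclic ring A to the same adduct 20. Because both bonds form on one face of the alkene, the C8a hydrogen lies cis to the sulfinyl group and C5 carries no hydrogen, so thermal syn elimination of benzenesulfenic acid can only give C4a=C8a (21), after which loss of methoxytrimethylsilane and tautomerisation aromatise ring A to the C5 phenol hydrogen-bonded to C4=O (22), and mild acid frees the C7 phenol. The closest known reaction types are Diels–Alder reactions of alpha-sulfinyl enones and sulfinylquinones with oxygenated dienes that shed the sulfoxide spontaneously, cycloadditions of chromones bearing an acceptor at C3 with siloxydienes, and resorcinol syntheses from 1-methoxy-1,3-bis(silyloxy)dienes and acetylenic ketones. No stereocentre survives from this step, since sulfur, C4a and C8a are erased on aromatisation, and C2, set in step 6, is remote from every bond made or broken under these neutral conditions. The step needs regioselectivity, secured by pairing the most nucleophilic diene terminus with the electrophilic beta carbon C8a, and chemoselectivity over the ring B diene and prenyl alkene, secured by the far higher reactivity and the excess of 19, which should also silylate the sulfenic acid released.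

**Compound list**
1 | 3-bromo-4-hydroxybenzaldehyde | O=Cc1ccc(O)c(Br)c1 | starting material
2 | 3-bromo-4-hydroxy-5-iodobenzaldehyde | O=Cc1cc(Br)c(O)c(I)c1 | intermediate
3 | 3-bromo-5-iodo-4-methoxybenzaldehyde | COc1c(Br)cc(C=O)cc1I | intermediate
4 | 2-methylbut-3-en-2-ol | C=CC(C)(C)O | starting material
5 | 3-bromo-5-[(E)-3-hydroxy-3-methylbut-1-enyl]-4-methoxybenzaldehyde | COc1c(Br)cc(C=O)cc1/C=C/C(C)(C)O | intermediate
6 | 4,4,5,5-tetramethyl-2-(3-methylbut-2-enyl)-1,3,2-dioxaborolane | CC(C)=CCB1OC(C)(C)C(C)(C)O1 | starting material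
7 | 3-[(E)-3-hydroxy-3-methylbut-1-enyl]-4-methoxy-5-(3-methylbut-2-enyl)benzaldehyde | COc1c(CC=C(C)C)cc(C=O)cc1/C=C/C(C)(C)O | intermediate
8 | 4-methoxy-3-[(E)-3-methylbuta-1,3-dienyl]-5-(3-methylbut-2-enyl)benzaldehyde | C=C(C)/C=C/c1cc(C=O)cc(CC=C(C)C)c1OC | intermediate
9 | 1-(tert-butyldimethylsilyloxy)-1-methoxyethene | C=C(OC)O[Si](C)(C)C(C)(C)C | starting material
10 | methyl (3S)-3-(tert-butyldimethylsilyloxy)-3-Ar-propanoate | C=C(C)/C=C/c1cc([C@@H](O[Si](C)(C)C(C)(C)C)CC(=O)OC)cc(CC=C(C)C)c1OC | intermediate
11 | methyl (3S)-3-hydroxy-3-Ar-propanoate | C=C(C)/C=C/c1cc([C@@H](O)CC(=O)OC)cc(CC=C(C)C)c1OC | intermediate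
12 | methyl phenyl sulfoxide (racemic) | CS(=O)c1ccccc1 | starting material
13 | (4S)-4-hydroxy-4-Ar-1-(phenylsulfinyl)butan-2-one, mixture at sulfur | C=C(C)/C=C/c1cc([C@@H](O)CC(=O)CS(=O)c2ccccc2)cc(CC=C(C)C)c1OC | intermediate
14 | N,N-dimethylformamide dimethyl acetal | COC(OC)N(C)C | starting material
15 | (5S)-1-(dimethylamino)-5-hydroxy-5-Ar-2-(phenylsulfinyl)pent-1-en-3-one, mixture at sulfur | C=C(C)/C=C/c1cc([C@@H](O)CC(=O)C(=CN(C)C)S(=O)c2ccccc2)cc(CC=C(C)C)c1OC | intermediate
16 | (2S)-2-Ar-5-(phenylsulfinyl)-2,3-dihydro-4H-pyran-4-one, mixture at sulfur | C=C(C)/C=C/c1cc([C@@H]2CC(=O)C(S(=O)c3ccccc3)=CO2)cc(CC=C(C)C)c1OC | intermediate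
17 | methyl acetoacetate | COC(=O)CC(C)=O | starting material
18 | methyl 3-(trimethylsilyloxy)but-2-enoate | COC(=O)C=C(C)O[Si](C)(C)C | intermediate
19 | 1-methoxy-1,3-bis(trimethylsilyloxy)buta-1,3-diene | C=C(O[Si](C)(C)C)C=C(OC)O[Si](C)(C)C | intermediate
20 | (2S)-5-methoxy-4a-(phenylsulfinyl)-5,7-bis(trimethylsilyloxy)-2-Ar-2,3,4a,5,8,8a-hexahydrochromen-4-one, cis-fused, mixture of diastereomers | C=C(C)/C=C/c1cc([C@@H]2CC(=O)C3(S(=O)c4ccccc4)C(OC)(O[Si](C)(C)C)C=C(O[Si](C)(C)C)CC3O2)cc(CC=C(C)C)c1OC | intermediate
21 | (2S)-5-methoxy-5,7-bis(trimethylsilyloxy)-2-Ar-2,3,5,8-tetrahydrochromen-4-one | C=C(C)/C=C/c1cc([C@@H]2CC(=O)C3=C(CC(O[Si](C)(C)C)=CC3(OC)O[Si](C)(C)C)O2)cc(CC=C(C)C)c1OC | intermediate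
22 | (2S)-5-hydroxy-2-Ar-7-(trimethylsilyloxy)chroman-4-one | C=C(C)/C=C/c1cc([C@@H]2CC(=O)c3c(O)cc(O[Si](C)(C)C)cc3O2)cc(CC=C(C)C)c1OC | intermediate
23 | (2S)-5,7-dihydroxy-2-{4-methoxy-3-[(E)-3-methylbuta-1,3-dienyl]-5-(3-methylbut-2-enyl)phenyl}chroman-4-one | C=C(C)/C=C/c1cc([C@@H]2CC(=O)c3c(O)cc(O)cc3O2)cc(CC=C(C)C)c1OC | target

**Step count and risks**
Total step count: 11. Longest linear sequence: 9 steps (steps 1 to 8 and step 11); steps 9 and 10 make the diene in a side branch.

Steps most likely to fail:

1. Step 11 (Proposed new method). The cycloaddition may be too slow on the oxygen-substituted enone at temperatures the silyl ketene acetal diene tolerates. A stepwise pathway may also open ring C by beta-elimination of O1 from the Michael intermediate before ring A closes, costing material and the integrity of C2. Fallback with known chemistry, setting out from aldehyde 8 and returning at 23, in which ring A is bought instead of built: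
   - 2',4',6'-trihydroxyacetophenone is protected with 3,4-dihydro-2H-pyran and PPTS to give 1-[2-hydroxy-4,6-bis(oxan-2-yloxy)phenyl]ethanone F1.
   - Claisen–Schmidt condensation of F1 with 8 (KOH, EtOH, 25 °C) should give the bis(tetrahydropyranyl) 2'-hydroxychalcone F2.
   - NaOAc in refluxing EtOH closes ring C by intramolecular oxa-Michael addition to the racemic bis(tetrahydropyranyl) flavanone F3.
   - PPTS in MeOH at 40 °C, mild enough for the dienyl chain, removes both acetals to give the racemic flavanone F4.
   - Preparative HPLC on a cellulose tris(3,5-dimethylphenylcarbamate) phase separates the enantiomers and delivers 23.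

2. Step 8. The Lewis acid may ionise or oligomerise the dienyl side chain, or the beta-hydroxy ketone may dehydrate or undergo retro-aldol cleavage before the oxygen closes onto the enaminone. Fallback setting out from aldehyde 8 and returning at 16, in which ring C is made first and sulfur is introduced afterwards:
   - Hetero-Diels–Alder reaction of 8 with (E)-1-methoxy-3-(trimethylsilyloxy)buta-1,3-diene, catalysed by Ti(OiPr)4 and the BINOL antipode that gives S, followed by brief CF3CO2H treatment at 0 °C, should give (2S)-2-Ar-2,3-dihydro-4H-pyran-4-one F5.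
   - Alpha-iodination of the enone (I2, pyridine, CH2Cl2) gives the 5-iodo enone F6.
   - C–S cross-coupling with thiophenol (Pd2(dba)3, Xantphos, iPr2NEt, dioxane, 80 °C) gives the 5-(phenylthio) enone F7.
   - Sulfur-selective oxidation with 2-(phenylsulfonyl)-3-phenyloxaziridine, which spares the alkenes, gives 16.

3. Step 4. The prenylboronate may add to the aldehyde by uncatalysed allylboration, and control of the coupling site on the allyl unit (linear versus branched) may be incomplete. Fallback setting out from bromide 5 and returning at 7: Stille coupling with tributyl(3-methylbut-2-enyl)stannane and Pd(PPh3)4 (zerovalent palladium) in DMF at 90 °C. The allylstannane is inert to aldehydes without a Lewis acid and normally couples at its unsubstituted terminus. This fallback makes no new compound (F0).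

**Further compounds**
F1 | step 11 | 1-[2-hydroxy-4,6-bis(oxan-2-yloxy)phenyl]ethanone, mixture at the acetal carbons | CC(=O)c1c(O)cc(OC2CCCCO2)cc1OC1CCCCO1
F2 | step 11 | (E)-1-[2-hydroxy-4,6-bis(oxan-2-yloxy)phenyl]-3-Ar-prop-2-en-1-one | C=C(C)/C=C/c1cc(/C=C/C(=O)c2c(O)cc(OC3CCCCO3)cc2OC4CCCCO4)cc(CC=C(C)C)c1OC
F3 | step 11 | racemic 5,7-bis(oxan-2-yloxy)-2-Ar-chroman-4-one | C=C(C)/C=C/c1cc(C2CC(=O)c3c(OC4CCCCO4)cc(OC4CCCCO4)cc3O2)cc(CC=C(C)C)c1OC
F4 | step 11 | racemic 5,7-dihydroxy-2-Ar-chroman-4-one | C=C(C)/C=C/c1cc(C2CC(=O)c3c(O)cc(O)cc3O2)cc(CC=C(C)C)c1OC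
F5 | step 8 | (2S)-2-Ar-2,3-dihydro-4H-pyran-4-one | C=C(C)/C=C/c1cc([C@@H]2CC(=O)C=CO2)cc(CC=C(C)C)c1OC
F6 | step 8 | (2S)-5-iodo-2-Ar-2,3-dihydro-4H-pyran-4-one | C=C(C)/C=C/c1cc([C@@H]2CC(=O)C(I)=CO2)cc(CC=C(C)C)c1OC
F7 | step 8 | (2S)-2-Ar-5-(phenylthio)-2,3-dihydro-4H-pyran-4-one | C=C(C)/C=C/c1cc([C@@H]2CC(=O)C(Sc3ccccc3)=CO2)cc(CC=C(C)C)c1OC
F0 | step 4 | none | none
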